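**Strategy.** The route rests on disconnecting C1–C14 of the trans-fused α-methylene-γ-lactone on the 14-membered ring: C14(O)–C1(H)–C15(=C17H2) is a homoallylic alcohol with a 1,1-disubstituted alkene, the retron of a [2,3]-Wittig shift. In one operation the key step contracts a 17-membered allyl propargyl ether (oxygen bridging C14 and C17) to the 14-membered carbocycle, forms C1–C14 and sets C1 and C14. The precursor, closed by simple O-alkylation, carries both lactones as reduced diols protected uniformly as TBS ethers (no allyl benzyl ethers), with the Z C1=C15 and Z C8=C9 (C19 cis to C10) alkenes and the C10 centre from (R)-epichlorohydrin already in place.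

Key step: step 22

**Remarks on the chemistry**

- Numbering (cembrane): ring C1–C14; C15/C16/C17 are the α-methylene lactone carbons (C16 carbonyl, C17 methylene); C18 is the methylene on C4; C19 is the butenolide carbonyl; C20 is the methyl on C12. The target is (1R,5R,10R,14S); 5β is taken as 5R, as drawn in the SMILES.
- Structure check: the ring-contraction precursor and product are stereochemically consistent with the target (anti C14/C1 pair from the ring-trans C1=C15 ether, C10 R). One point needs care: a Baylis–Hillman allylic bromide has the chain cis to CH2Br. The bromomethyl carbon is therefore made C16 (silyl ether) and the ester carbon C17 (chloride); the opposite assignment would give the Z ring alkene and the cis lactone.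
- Precursor design: C10, C16 and C19 oxygens are all TBS ethers. A PMB ether on C16 or C19 would be an allyl benzyl ether, itself a Wittig substrate under the same base; uniform silylation also allows one global deprotection.
- Chiral base: the enantiomer of lithium bis(1-phenylethyl)amide matched with the 10R centre is chosen by trial; the two anti products are diastereomers and separable.

**Fragment C8–C14/C19 (steps 1–8)**

Step 1
Reactants: 1 propargyl alcohol
Product: 2 4-methoxybenzyl propargyl ether
Conditions: NaH, PMBCl, n-Bu4NI (cat.), THF, 0 °C → rt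
Reagents that add atoms: 4-methoxybenzyl chloride, COc1ccc(CCl)cc1
Why: Williamson etherification; the PMB ether on the future C14 oxygen should survive the organolithium, hydride and basic steps and is removable oxidatively (step 20) without touching silyl ethers.

Step 2
Reactants: 2 4-methoxybenzyl propargyl ether; 3 (R)-epichlorohydrin
Product: 5 (R)-1-chloro-6-[(4-methoxybenzyl)oxy]hex-4-yn-2-ol, via lithium acetylide of 2 4 (not isolated)
Conditions: n-BuLi, THF, −78 °C; BF3·OEt2, then 3, −78 °C; aq. NH4Cl
Reagents that add atoms: none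
Why: BF3-mediated alkynylation of an epoxide (Yamaguchi–Hirao) should open the unsubstituted epoxide carbon (future C11) at −78 °C, leaving the chloromethyl group and the C10 stereocentre of 3 untouched.

Step 3
Reactants: 5 (R)-1-chloro-6-[(4-methoxybenzyl)oxy]hex-4-yn-2-ol
Product: 6 (R)-2-{4-[(4-methoxybenzyl)oxy]but-2-yn-1-yl}oxirane
Conditions: K2CO3, MeOH, rt
Reagents that add atoms: none
Why: Intramolecular Williamson closure of the chlorohydrin moves the electrophilic site to the former chloromethyl carbon (future C9) without touching C10.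

Step 4
Reactants: 6 (R)-2-{4-[(4-methoxybenzyl)oxy]but-2-yn-1-yl}oxirane; 7 (phenylthio)acetic acid
Product: 9 (5R)-5-{4-[(4-methoxybenzyl)oxy]but-2-yn-1-yl}-3-(phenylthio)dihydrofuran-2(3H)-one (C3 epimers), via (4R)-4-hydroxy-8-[(4-methoxybenzyl)oxy]-2-(phenylthio)oct-6-ynoic acid 8 (not isolated)
Conditions: 7, LDA (2.1 equiv), THF, −78 → 0 °C; then 6, 0 °C → rt; aq. HCl; PPTS (cat.), toluene, 60 °C
Reagents that add atoms: none
Why: Epoxide opening by a carboxylic acid dianion at the CH2 terminus followed by acid-induced γ-lactonisation should install C8 and C19; only C9 is attacked, so C10 keeps its configuration.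

Step 5
Reactants: 9 (5R)-3-(phenylthio) lactone
Product: 11 (R)-5-{4-[(4-methoxybenzyl)oxy]but-2-yn-1-yl}furan-2(5H)-one, via the 3-(phenylsulfinyl) lactone 10 (not isolated)
Conditions: mCPBA (1.0 equiv), CH2Cl2, −78 °C; then CaCO3, toluene, 110 °C
Reagents that add atoms: none
Why: Chemoselective sulfide oxidation and thermal sulfoxide syn-elimination can only proceed toward C9 and should give the butenolide; alkyne and PMB ether are inert to one equivalent of peracid at −78 °C.

Step 6
Reactants: 11 (R)-5-substituted furan-2(5H)-one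
Product: 12 (R)-3-iodo-5-{4-[(4-methoxybenzyl)oxy]but-2-yn-1-yl}furan-2(5H)-one
Conditions: I2, pyridine, CH2Cl2, rt, dark
Reagents that add atoms: iodine, II
Why: Pyridine-mediated α-iodination of an α,β-unsaturated carbonyl compound (Baylis–Hillman-type addition of pyridine, iodination of the enolate, elimination) should place iodine on C8; the weakly basic medium should not epimerise C10, and unactivated iodine does not add to the internal alkyne.

Step 7
Reactants: 12 (R)-3-iodobutenolide
Product: 13 (4R,2E)-2-iodo-8-[(4-methoxybenzyl)oxy]oct-2-en-6-yne-1,4-diol (CH2OH cis to the carbinol carbon)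
Conditions: DIBAL-H (4 equiv), CH2Cl2, −78 → 0 °C; Rochelle salt
Reagents that add atoms: none
Why: DIBAL reduction of a butenolide through the lactol to the ene-1,4-diol; the ring fixes C19 cis to C10 on C8=C9, and vinyl iodide, alkyne and PMB ether should not be reduced.

Step 8
Reactants: 13 iodo diol
Product: 14 bis-TBS ether of 13 (C10–OTBS, C19–OTBS, C8–I, C14–OPMB)
Conditions: TBSCl, imidazole, DMF, rt
Reagents that add atoms: tert-butyldimethylsilyl chloride, CC(C)(C)[Si](C)(C)Cl
Why: Imidazole-promoted silylation of both hydroxyls in one operation; uniform TBS protection removes any need to differentiate the diol.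

**Fragment C1–C7/C15–C18 (steps 9–16)**

Step 9
Reactants: 15 pent-4-yn-1-ol
Product: 17 (E)-5-iodo-4-methylpent-4-en-1-ol, via O-aluminated (E)-alkenyldimethylalane 16 (not isolated)
Conditions: Me3Al (3 equiv), Cp2ZrCl2 (25 mol %), CH2Cl2, 0 °C → rt; then I2, THF, −30 → 0 °C; aq. K2CO3
Reagents that add atoms: trimethylaluminium, C[Al](C)C; iodine, II
Why: Zr-catalysed syn-carboalumination of a terminal alkyne (Negishi carboalumination) puts methyl (C18) on C4 and aluminium on C5, and iodinolysis with retention should give the E alkene geometry of C4=C5.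

Step 10
Reactants: 17 (E)-5-iodo-4-methylpent-4-en-1-ol
Product: 18 (E)-5-iodo-4-methylpent-4-enal
Conditions: TEMPO (10 mol %), PhI(OAc)2, CH2Cl2, rt
Reagents that add atoms: none
Why: Oxoammonium (TEMPO) oxidation of a primary alcohol should stop at the aldehyde (C1) under anhydrous conditions and tolerates the vinyl iodide.

Step 11
Reactants: 18 (E)-5-iodo-4-methylpent-4-enal; 19 methyl acrylate
Product: 20 methyl (6E)-3-hydroxy-7-iodo-6-methyl-2-methylidenehept-6-enoate (racemic)
Conditions: DABCO (0.5 equiv), 19 (3 equiv), MeOH, rt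
Reagents that add atoms: none
Why: Morita–Baylis–Hillman reaction forms C1–C15; the new carbinol centre is racemic but is destroyed in step 12.

Step 12
Reactants: 20 Baylis–Hillman adduct
Product: 21 methyl (2Z,6E)-2-(bromomethyl)-7-iodo-6-methylhepta-2,6-dienoate
Conditions: NBS, Me2S, CH2Cl2, 0 °C → rt
Reagents that add atoms: N-bromosuccinimide, O=C1CCC(=O)N1Br
Why: Bromination with allylic transposition (SN2′ attack of bromide on the alkoxysulfonium salt) should give the thermodynamically preferred trisubstituted enoate with the chain (C2) cis to CH2Br and trans to the ester, which sets the C1=C15 geometry.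

Step 13
Reactants: 21 allylic bromide
Product: 22 methyl (2E,6E)-2-(acetoxymethyl)-7-iodo-6-methylhepta-2,6-dienoate
Conditions: KOAc, DMF, rt
Reagents that add atoms: potassium acetate, CC(=O)[O-].[K+]
Why: SN2 displacement of the primary allylic bromide by acetate with retention of alkene geometry makes the bromomethyl carbon the oxygenated C16, cis to C2.

Step 14
Reactants: 22 allylic acetate
Product: 23 methyl (2E,6E)-2-(hydroxymethyl)-7-iodo-6-methylhepta-2,6-dienoate
Conditions: K2CO3 (0.2 equiv), MeOH, 0 °C
Reagents that add atoms: none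
Why: Base-catalysed methanolysis removes the acetate, while exchange at the conjugated methyl ester is degenerate.

Step 15
Reactants: 23 allylic alcohol
Product: 24 methyl (2E,6E)-2-{[(tert-butyldimethylsilyl)oxy]methyl}-7-iodo-6-methylhepta-2,6-dienoate
Conditions: TBSCl, imidazole, CH2Cl2, rt
Reagents that add atoms: tert-butyldimethylsilyl chloride, CC(C)(C)[Si](C)(C)Cl
Why: Standard silylation gives C16–OTBS, the same protecting group as on C10 and C19.

Step 16
Reactants: 24 vinyl iodide ester; 25 vinylboronic acid pinacol ester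
Product: 26 methyl (2E,6E)-2-{[(tert-butyldimethylsilyl)oxy]methyl}-6-methylnona-2,6,8-trienoate
Conditions: PdCl2(dppf)·CH2Cl2 (5 mol %), K3PO4, THF/H2O, 60 °C
Reagents that add atoms: none
Why: Suzuki–Miyaura coupling of the alkenyl iodide with retention of geometry should give the 1,3-diene (C4=C5–C6=C7), whose terminal vinyl group is the handle for hydroboration.

**Union, macrocyclisation, ring contraction and endgame (steps 17–27)**

Step 17
Reactants: 26 triene ester; 14 bis-TBS vinyl iodide
Product: 28 coupled ester, methyl (2E,6E,10Z,12R)-12-(TBSO)-2,10-bis(TBSO-methyl)-16-(PMBO)-6-methylhexadeca-2,6,10-trien-14-ynoate (C17 = CO2Me, C14–OPMB), via B-alkyl-9-BBN from 26 (boron on C7) 27 (not isolated)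
Conditions: 9-BBN (1.2 equiv), THF, 0 °C → rt, then H2O (quench of excess B–H); 14, PdCl2(dppf) (7 mol %), AsPh3, aq. Cs2CO3, DMF, rt
Reagents that add atoms: none
Why: B-alkyl Suzuki–Miyaura coupling: 9-BBN should hydroborate only the terminal vinyl group (boron at C7), and Pd-catalysed sp3–sp2 coupling then forms C7–C8 with retention of the C8=C9 geometry while ester, alkyne, silyl and PMB ethers are tolerated.

Step 18
Reactants: 28 coupled ester
Product: 29 allylic alcohol (C17–OH, trans to C2 on C1=C15)
Conditions: DIBAL-H (2.5 equiv), CH2Cl2, −78 °C; Rochelle salt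
Reagents that add atoms: none
Why: DIBAL 1,2-reduction of the conjugated ester turns the ester carbon into the C17 carbinol; alkyne, silyl and PMB ethers should be unaffected at −78 °C.

Step 19
Reactants: 29 allylic alcohol
Product: 31 E-allylic chloride (C17–Cl), via C17 mesylate 30 (not isolated)
Conditions: MsCl, 2,4,6-collidine, LiCl, DMF, 0 °C
Reagents that add atoms: lithium chloride, [Li+].[Cl-]
Why: Mesylation and in situ SN2 displacement by chloride under buffered conditions should give the primary allylic chloride without allylic transposition or E/Z scrambling.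

Step 20
Reactants: 31 allylic chloride
Product: 32 hydroxy chloride (C14–OH, C17–Cl)
Conditions: DDQ, CH2Cl2/pH 7 buffer, 0 °C
Reagents that add atoms: none
Why: Oxidative PMB cleavage by DDQ (hydride abstraction at the electron-rich benzylic position) should free only C14–OH; TBS ethers and the allylic chloride are inert.

Step 21
Reactants: 32 hydroxy chloride
Product: 33 17-membered allyl propargyl ether (oxygen bridging C14 and C17; 10R; C1=C15 Z, C4=C5 E, C8=C9 Z; three OTBS)
Conditions: NaH, n-Bu4NI (cat.), THF, 50 °C, syringe-pump addition (final ca. 2 mM)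
Reagents that add atoms: none
Why: Intramolecular Williamson etherification under high dilution: the propargylic alkoxide displaces the primary allylic chloride (SN2, iodide catalysis), and the rigid alkyne and three trisubstituted alkenes restrict the chain enough for 17-membered ring closure.

Step 22
Reactants: 33 17-membered allyl propargyl ether
Product: 35 14-membered propargylic alcohol (1R,10R,14R; C15=C17 exocyclic methylene; three OTBS), via C14-lithiated 33 34 (not isolated)
Conditions: the enantiomer of C2-symmetric bis(1-phenylethyl)amine that gives (1R,10R,14R)-35, n-BuLi, THF, −78 °C; then 33, −78 → −30 °C; aq. NH4Cl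
Reagents that add atoms: none
Why: The amide should remove the propargylic, oxygen-flanked C14–H, the most acidic C–H now that no benzylic ether is present, and the carbanion adds to C1 through a five-membered envelope transition state as O–C17 breaks, so that C15=C17 becomes the exocyclic methylene and oxygen the C14 alkoxide. This is a [2,3]-sigmatropic Wittig rearrangement, the known ring contraction of macrocyclic allyl propargyl ethers. The 14-membered carbocycle arises by a three-atom ring contraction inside the 17-membered ring (C1–C14 formed), not by an end-to-end C–C cyclisation. The anti C14/C1 relationship (the trans-lactone pair) should follow from the Z C1=C15 geometry with the alkynyl group exo in the envelope, reinforced by the C16 substituent on C15. The absolute sense relative to C10 is imposed by the chiral lithium amide, and the alternative anti product is a separable diastereomer. The step needs [2,3] over [1,2] shift and C14 over C17 or C11 deprotonation, which low temperature, the amide base and the higher propargylic acidity should secure.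

Step 23
Reactants: 35 propargylic alcohol
Product: 37 (Z)-C12 vinyl iodide (iodine cis to C14; 1R,10R,14R), via cyclic alkenyl(alkoxy)aluminate 36 (not isolated)
Conditions: Red-Al (3 equiv), THF, 0 °C → rt; then I2, −78 → 0 °C; aq. Na2S2O3/Rochelle salt
Reagents that add atoms: iodine, II
Why: Alkoxide-directed trans-hydroalumination of the propargylic alcohol should place aluminium on C12 in a five-membered alkoxyaluminate, and iodinolysis with retention gives the Z vinyl iodide.

Step 24
Reactants: 37 vinyl iodide
Product: 38 C12-methyl allylic alcohol (C12=C13 E, C20 cis to C14; 1R,10R,14S; three OTBS)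
Conditions: MeLi, CuI (Me2CuLi, 5 equiv), Et2O, 0 °C → rt; aq. NH4Cl/NH3
Reagents that add atoms: lithium dimethylcuprate (from MeLi and CuI), [Li+].C[Cu-]C
Why: Cuprate cross-coupling with an alkenyl iodide proceeds with retention and should give the E C12-methyl alkene; the C14 descriptor changes to S by priority only.

Step 25
Reactants: 38 tris-TBS ether
Product: 39 tetraol (C10, C14, C16, C19 hydroxyls)
Conditions: TBAF (4 equiv), THF, rt; aq. NH4Cl
Reagents that add atoms: none
Why: Fluoride-mediated desilylation should remove all three TBS groups in one operation.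

Step 26
Reactants: 39 tetraol
Product: 41 ovatodiolide, via bis-lactol 40 (not isolated)
Conditions: TEMPO (0.3 equiv), PhI(OAc)2 (5 equiv), CH2Cl2, rt
Reagents that add atoms: none
Why: TEMPO/PhI(OAc)2 oxidative lactonisation: the two primary allylic alcohols should be oxidised selectively to aldehydes, each trapped by its γ-hydroxyl (C14–OH, C10–OH) as a lactol that is oxidised on to the lactone, leaving C1, C10 and C14 untouched.

Step 27
Reactants: 41 ovatodiolide
Product: 42 4-methylene-5β-hydroperoxyovatodiolide
Conditions: O2, tetraphenylporphyrin (cat.), visible light, CH2Cl2, −20 °C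
Reagents that add atoms: dioxygen (as singlet oxygen), O=O
Why: Schenck ene reaction: singlet oxygen should attack the most electron-rich alkene (C4=C5), abstract hydrogen from C18 on the disubstituted side (cis effect) and deliver OOH to C5 suprafacially with shift of the double bond to C4=C18; the C5 configuration is set by peripheral attack on the exposed face of the E alkene in the macrocycle.

**Compound list**

1 | propargyl alcohol | C#CCO | starting material
2 | 4-methoxybenzyl propargyl ether | C#CCOCc1ccc(OC)cc1 | intermediate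
3 | (R)-epichlorohydrin | ClC[C@H]1CO1 | starting material
4 | lithium acetylide of 2 | [Li]C#CCOCc1ccc(OC)cc1 | intermediate
5 | (R)-1-chloro-6-[(4-methoxybenzyl)oxy]hex-4-yn-2-ol | ClC[C@H](O)CC#CCOCc1ccc(OC)cc1 | intermediate
6 | (R)-2-{4-[(4-methoxybenzyl)oxy]but-2-yn-1-yl}oxirane | COc1ccc(COCC#CC[C@@H]2CO2)cc1 | intermediate
7 | (phenylthio)acetic acid | OC(=O)CSc1ccccc1 | starting material
8 | (4R)-4-hydroxy-8-[(4-methoxybenzyl)oxy]-2-(phenylthio)oct-6-ynoic acid | OC(=O)C(Sc1ccccc1)C[C@H](O)CC#CCOCc1ccc(OC)cc1 | intermediate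
9 | (5R)-5-{4-[(4-methoxybenzyl)oxy]but-2-yn-1-yl}-3-(phenylthio)dihydrofuran-2(3H)-one | O=C1O[C@H](CC#CCOCc2ccc(OC)cc2)CC1Sc1ccccc1 | intermediate
10 | (5R)-5-{4-[(4-methoxybenzyl)oxy]but-2-yn-1-yl}-3-(phenylsulfinyl)dihydrofuran-2(3H)-one | O=C1O[C@H](CC#CCOCc2ccc(OC)cc2)CC1S(=O)c1ccccc1 | intermediate
11 | (R)-5-{4-[(4-methoxybenzyl)oxy]but-2-yn-1-yl}furan-2(5H)-one | O=C1C=C[C@@H](CC#CCOCc2ccc(OC)cc2)O1 | intermediate
12 | (R)-3-iodo-5-{4-[(4-methoxybenzyl)oxy]but-2-yn-1-yl}furan-2(5H)-one | O=C1C(I)=C[C@@H](CC#CCOCc2ccc(OC)cc2)O1 | intermediate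
13 | (4R,2E)-2-iodo-8-[(4-methoxybenzyl)oxy]oct-2-en-6-yne-1,4-diol | OC/C(I)=C\[C@H](O)CC#CCOCc1ccc(OC)cc1 | intermediate
14 | (4R,2E)-1,4-bis(tert-butyldimethylsilyloxy)-2-iodo-8-[(4-methoxybenzyl)oxy]oct-2-en-6-yne | CC(C)(C)[Si](C)(C)OC/C(I)=C\[C@H](O[Si](C)(C)C(C)(C)C)CC#CCOCc1ccc(OC)cc1 | intermediate
15 | pent-4-yn-1-ol | C#CCCCO | starting material
16 | O-aluminated (E)-alkenyldimethylalane from 15 | C/C(CCCO[Al](C)C)=C\[Al](C)C | intermediate
17 | (E)-5-iodo-4-methylpent-4-en-1-ol | C/C(CCCO)=C\I | intermediate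
18 | (E)-5-iodo-4-methylpent-4-enal | C/C(CCC=O)=C\I | intermediate
19 | methyl acrylate | C=CC(=O)OC | starting material
20 | methyl (6E)-3-hydroxy-7-iodo-6-methyl-2-methylidenehept-6-enoate (racemic) | C=C(C(=O)OC)C(O)CC/C(C)=C/I | intermediate
21 | methyl (2Z,6E)-2-(bromomethyl)-7-iodo-6-methylhepta-2,6-dienoate | COC(=O)/C(CBr)=C/CC/C(C)=C/I | intermediate
22 | methyl (2E,6E)-2-(acetoxymethyl)-7-iodo-6-methylhepta-2,6-dienoate | COC(=O)/C(COC(C)=O)=C/CC/C(C)=C/I | intermediate
23 | methyl (2E,6E)-2-(hydroxymethyl)-7-iodo-6-methylhepta-2,6-dienoate | COC(=O)/C(CO)=C/CC/C(C)=C/I | intermediate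
24 | methyl (2E,6E)-2-{[(tert-butyldimethylsilyl)oxy]methyl}-7-iodo-6-methylhepta-2,6-dienoate | COC(=O)/C(CO[Si](C)(C)C(C)(C)C)=C/CC/C(C)=C/I | intermediate
25 | vinylboronic acid pinacol ester | C=CB1OC(C)(C)C(C)(C)O1 | starting material
26 | methyl (2E,6E)-2-{[(tert-butyldimethylsilyl)oxy]methyl}-6-methylnona-2,6,8-trienoate | COC(=O)/C(CO[Si](C)(C)C(C)(C)C)=C/CC/C(C)=C/C=C | intermediate
27 | B-alkyl-9-BBN from 26 (boron on C7) | COC(=O)/C(CO[Si](C)(C)C(C)(C)C)=C/CC/C(C)=C/CCB1C2CCCC1CCC2 | intermediate
28 | coupled ester (C17 = CO2Me, C14–OPMB, three OTBS) | COC(=O)/C(CO[Si](C)(C)C(C)(C)C)=C/CC/C(C)=C/CC/C(CO[Si](C)(C)C(C)(C)C)=C/[C@H](O[Si](C)(C)C(C)(C)C)CC#CCOCc1ccc(OC)cc1 | intermediate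
29 | allylic alcohol (C17–OH) | OC/C(CO[Si](C)(C)C(C)(C)C)=C/CC/C(C)=C/CC/C(CO[Si](C)(C)C(C)(C)C)=C/[C@H](O[Si](C)(C)C(C)(C)C)CC#CCOCc1ccc(OC)cc1 | intermediate
30 | C17 mesylate | CS(=O)(=O)OC/C(CO[Si](C)(C)C(C)(C)C)=C/CC/C(C)=C/CC/C(CO[Si](C)(C)C(C)(C)C)=C/[C@H](O[Si](C)(C)C(C)(C)C)CC#CCOCc1ccc(OC)cc1 | intermediate
31 | E-allylic chloride (C17–Cl, C14–OPMB) | ClC/C(CO[Si](C)(C)C(C)(C)C)=C/CC/C(C)=C/CC/C(CO[Si](C)(C)C(C)(C)C)=C/[C@H](O[Si](C)(C)C(C)(C)C)CC#CCOCc1ccc(OC)cc1 | intermediate
32 | hydroxy chloride (C14–OH, C17–Cl) | ClC/C(CO[Si](C)(C)C(C)(C)C)=C/CC/C(C)=C/CC/C(CO[Si](C)(C)C(C)(C)C)=C/[C@H](O[Si](C)(C)C(C)(C)C)CC#CCO | intermediate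
33 | 17-membered allyl propargyl ether (10R) | O1CC#CC[C@@H](O[Si](C)(C)C(C)(C)C)/C=C(CO[Si](C)(C)C(C)(C)C)/CC/C=C(C)/CC/C=C(CO[Si](C)(C)C(C)(C)C)/C1 | intermediate
34 | C14-lithiated 33 | [Li]C1C#CC[C@@H](O[Si](C)(C)C(C)(C)C)/C=C(CO[Si](C)(C)C(C)(C)C)/CC/C=C(C)/CC/C=C(CO[Si](C)(C)C(C)(C)C)/CO1 | intermediate
35 | 14-membered propargylic alcohol (1R,10R,14R) | C=C(CO[Si](C)(C)C(C)(C)C)[C@H]1CC/C(C)=C/CC/C(CO[Si](C)(C)C(C)(C)C)=C/[C@H](O[Si](C)(C)C(C)(C)C)CC#C[C@@H]1O | intermediate
36 | sodium cyclic alkenyl(alkoxy)bis(2-methoxyethoxy)aluminate (Al on C12) | C=C(CO[Si](C)(C)C(C)(C)C)[C@H]1CC/C(C)=C/CC/C(CO[Si](C)(C)C(C)(C)C)=C/[C@H](O[Si](C)(C)C(C)(C)C)CC2=C[C@@H]1O[Al-]2(OCCOC)OCCOC.[Na+] | intermediate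
37 | (Z)-C12 vinyl iodide (1R,10R,14R) | C=C(CO[Si](C)(C)C(C)(C)C)[C@H]1CC/C(C)=C/CC/C(CO[Si](C)(C)C(C)(C)C)=C/[C@H](O[Si](C)(C)C(C)(C)C)C/C(I)=C/[C@@H]1O | intermediate
38 | C12-methyl allylic alcohol, tris-TBS ether (1R,10R,14S) | C=C(CO[Si](C)(C)C(C)(C)C)[C@H]1CC/C(C)=C/CC/C(CO[Si](C)(C)C(C)(C)C)=C/[C@H](O[Si](C)(C)C(C)(C)C)C/C(C)=C/[C@@H]1O | intermediate
39 | tetraol (1R,10R,14S) | C=C(CO)[C@H]1CC/C(C)=C/CC/C(CO)=C/[C@H](O)C/C(C)=C/[C@@H]1O | intermediate
40 | bis-lactol | C=C1C(O)O[C@H]2/C=C(\C)C[C@@H]3C=C(CC/C=C(C)/CC[C@H]12)C(O)O3 | intermediate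
41 | ovatodiolide | C=C1C(=O)O[C@H]2/C=C(\C)C[C@@H]3C=C(CC/C=C(C)/CC[C@H]12)C(=O)O3 | intermediate
42 | 4-methylene-5β-hydroperoxyovatodiolide (1R,5R,10R,14S) | C=C1C(=O)O[C@H]2/C=C(\C)C[C@@H]3C=C(CC[C@@H](OO)C(=C)CC[C@H]12)C(=O)O3 | target

**Step count.** Total: 27 steps. Longest linear sequence: 19 steps (1–8, then 17–27; the branch 9–16, then 17–27 is equally long).

**Steps most likely to fail**

Step 22. The deprotonation/rearrangement may not discriminate the two faces relative to C10, giving both anti diastereomers. The carbanion may also take the [1,2]-shift, or C11 may be deprotonated with loss of the C10 silyloxy group. The fallback forms the same C1–C14 bond by intramolecular carbonyl allylation instead of ring contraction. It sets out from 32: MnO2 oxidation of the propargylic alcohol should give the ynal chloride F1. CrCl2 with LiI in THF under high dilution (with a chiral oxazoline–sulfonamide ligand if facial control is needed) converts the allylic chloride into the allylchromium species. This adds through its γ-carbon C1 to the C14 aldehyde in a chair transition state (Nozaki–Hiyama–Kishi allylation; anti product, exocyclic C15=C17). The route is rejoined at 35.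

Step 27. Singlet oxygen may be delivered to the other face of C4=C5, so that the C5 epimer predominates. The fallback keeps the ene reaction for regiochemistry but sets C5 by inversion. It sets out from 41, whose photo-oxygenation would then give the 5-epi-hydroperoxide F2. Triphenylphosphine reduces it to the 5-epi allylic alcohol F3. MsCl/Et3N at −20 °C gives the 5-epi mesylate F4. SN2 displacement with the caesium salt of 2-methoxyprop-2-yl hydroperoxide in DMF at 0 °C (inversion at C5) gives the peroxy ketal F5. Aqueous acetic acid in THF releases the hydroperoxide, rejoining the route at 42.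

Step 21. Intermolecular alkylation (oligomers) or SN2′/elimination at the allylic chloride may outrun closure of the 17-membered ring. The fallback makes the ether bond intermolecularly and closes the ring at C7–C8. It sets out from 14 and 26. DDQ on 14 gives the vinyl iodide propargylic alcohol F6. DIBAL on 26 gives the trienol F7, which is converted via the trienyl mesylate F8 into the trienyl chloride F9 (MsCl, collidine, LiCl). NaH-mediated Williamson etherification of F6 with F9 gives the acyclic ether F10. Hydroboration of its terminal vinyl group with 9-BBN gives the borane F11. Intramolecular B-alkyl Suzuki–Miyaura coupling under high dilution (PdCl2(dppf), AsPh3, Cs2CO3) closes the ring, rejoining the route at 33.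

**Further compounds**

F1 | step 22 | ynal chloride (C14 aldehyde, C17–Cl) | ClC/C(CO[Si](C)(C)C(C)(C)C)=C/CC/C(C)=C/CC/C(CO[Si](C)(C)C(C)(C)C)=C/[C@H](O[Si](C)(C)C(C)(C)C)CC#CC=O
F2 | step 27 | 5-epi-hydroperoxide (5S) | C=C1C(=O)O[C@H]2/C=C(\C)C[C@@H]3C=C(CC[C@H](OO)C(=C)CC[C@H]12)C(=O)O3
F3 | step 27 | 5-epi allylic alcohol (5S) | C=C1C(=O)O[C@H]2/C=C(\C)C[C@@H]3C=C(CC[C@H](O)C(=C)CC[C@H]12)C(=O)O3
F4 | step 27 | 5-epi mesylate (5S) | C=C1C(=O)O[C@H]2/C=C(\C)C[C@@H]3C=C(CC[C@H](OS(C)(=O)=O)C(=C)CC[C@H]12)C(=O)O3
F5 | step 27 | peroxy ketal (5R, 2-methoxyprop-2-yl peroxide) | C=C1C(=O)O[C@H]2/C=C(\C)C[C@@H]3C=C(CC[C@@H](OOC(C)(C)OC)C(=C)CC[C@H]12)C(=O)O3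
F6 | step 21 | vinyl iodide propargylic alcohol (14 without PMB) | CC(C)(C)[Si](C)(C)OC/C(I)=C\[C@H](O[Si](C)(C)C(C)(C)C)CC#CCO
F7 | step 21 | trienol (26 reduced at C17) | OC/C(CO[Si](C)(C)C(C)(C)C)=C/CC/C(C)=C/C=C
F8 | step 21 | trienyl mesylate | CS(=O)(=O)OC/C(CO[Si](C)(C)C(C)(C)C)=C/CC/C(C)=C/C=C
F9 | step 21 | trienyl chloride | ClC/C(CO[Si](C)(C)C(C)(C)C)=C/CC/C(C)=C/C=C
F10 | step 21 | acyclic allyl propargyl ether (vinyl iodide and diene termini) | C=C/C=C(C)/CC/C=C(CO[Si](C)(C)C(C)(C)C)/COCC#CC[C@@H](O[Si](C)(C)C(C)(C)C)/C=C(/I)CO[Si](C)(C)C(C)(C)C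
F11 | step 21 | 9-BBN adduct of F10 (boron on C7) | C1CCC2CCCC1B2CC/C=C(C)/CC/C=C(CO[Si](C)(C)C(C)(C)C)/COCC#CC[C@@H](O[Si](C)(C)C(C)(C)C)/C=C(/I)CO[Si](C)(C)C(C)(C)C
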